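The eleven-membered ring (C1 = ester carbon, C4 = carbinol carbon, C11 = gem-dimethyl carbon) is disconnected at C9–C10, the one ring bond without neighbouring functionality: C10 is the CH2 beside quaternary C11, C9 the CH2 beyond C8, which is allylic to the (Z)-C6=C7 alkene. Drawn as C9=C10 it is the only disubstituted alkene of a humulene-type triene, so ring-closing metathesis of an acyclic tetraene with a vinyl group on C11 (installed together with the C1 stereocentre by reverse prenylation) and an allyl group on C7 closes the ring in one operation; diimide then saturates this alkene alone. The precursor is the silyl-protected C1 vanillate with both stereocentres and both trisubstituted alkenes in place.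

Key step: step 10

Remark 1: ring numbering used throughout is C1 (ester-bearing CH), C2=C3(Me), C4 (carbinol), C5, C6=C7(Me), C8, C9, C10, C11 (CMe2); the target is (1R,2E,4S,6Z).
Remark 2: the C9=C10 alkene of 22 is drawn E (as in humulene); the Z isomer would serve equally, because step 11 removes this alkene.
Remark 3: the facial selectivities of steps 2 and 7 are assigned from the closed transition-state models of the parent allylborations and are assumptions to be verified on 6 and 16.

Step 1
Reactants: 1 2,2-dimethoxyacetaldehyde (60% aqueous solution); 2 2-(triphenyl-λ5-phosphanylidene)propanal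
Product: 3 (2E)-4,4-dimethoxy-2-methylbut-2-enal
Conditions: toluene, 90 °C
Reagents that add atoms: none
Why: Wittig olefination: the formyl-stabilised α-methyl ylide reacts only with the more electrophilic aliphatic aldehyde 1 and, under thermodynamic control, should give the (E)-trisubstituted enal, so that C1 and C4 end up trans across the future C2=C3 alkene.

Step 2
Reactants: 3 (2E)-4,4-dimethoxy-2-methylbut-2-enal; 4 allenylboronic acid pinacol ester
Product: 6 (4S,5E)-7,7-dimethoxy-5-methylhept-5-en-1-yn-4-ol, via pinacol borate ester 5 (not isolated)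
Conditions: (S)-TRIP [(S)-3,3'-bis(2,4,6-triisopropylphenyl)-1,1'-binaphthyl-2,2'-diyl hydrogen phosphate] (10 mol %), 4 Å MS, toluene, 0 °C; then aqueous work-up
Reagents that add atoms: none
Why: Chiral-phosphoric-acid-catalysed propargylboration of an enal: the allenylboronate transfers its γ-carbon through a closed six-membered transition state in which the acid activates the boronate oxygen and binds the formyl hydrogen, and the (S)-acid (mirror image of the Re-selective (R)-acid of the parent allylboration) should direct attack on the Si face, which sets C4 as S.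

Step 3
Reactants: 6 (4S,5E)-7,7-dimethoxy-5-methylhept-5-en-1-yn-4-ol; 7 3-bromoprop-1-ene (allyl bromide)
Product: 8 (2E,4S)-1,1-dimethoxy-3-methyldeca-2,9-dien-6-yn-4-ol
Conditions: CuI (20 mol %), K2CO3, Bu4NBr, DMF, rt
Reagents that add atoms: none
Why: Copper-catalysed sp–sp3 coupling (alkynylcopper plus allyl bromide) should give the skipped 1,4-enyne under carbonate base without touching the free alcohol, the acetal or the C4 centre.

Step 4
Reactants: 8 (2E,4S)-1,1-dimethoxy-3-methyldeca-2,9-dien-6-yn-4-ol
Product: 10 (2E,4S,6Z)-1,1-dimethoxy-3,7-dimethyldeca-2,6,9-trien-4-ol, via alkenylmagnesium alkoxide 9 (not isolated)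
Conditions: MeMgBr (5 equiv), Fe(acac)3 (20 mol %), THF, −78 to 0 °C; then H2O
Reagents that add atoms: methylmagnesium bromide, C[Mg]Br
Why: Alkoxide-directed iron-catalysed syn-carbomagnesiation of a homopropargylic alcohol: the magnesium alkoxide steers methyl to the distal alkyne carbon C7 and the metal to the proximal C6 (five-membered chelate), so that protonation should leave H cis to the new methyl and the allyl group cis to C5, i.e. the (6Z)-alkene, while acetal and alkenes are inert to the Grignard reagent.

Step 5
Reactants: 10 (2E,4S,6Z)-1,1-dimethoxy-3,7-dimethyldeca-2,6,9-trien-4-ol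
Product: 11 tert-butyl{[(2E,4S,6Z)-1,1-dimethoxy-3,7-dimethyldeca-2,6,9-trien-4-yl]oxy}dimethylsilane
Conditions: TBSCl, imidazole, DMAP (cat.), DMF, rt
Reagents that add atoms: tert-butyldimethylsilyl chloride, CC(C)(C)[Si](C)(C)Cl
Why: Standard silyl ether formation caps the C4 hydroxyl so that it stays protected until the last step and cannot interfere with the borane, the acylation or the ruthenium carbene.

Step 6
Reactants: 11 tert-butyl{[(2E,4S,6Z)-1,1-dimethoxy-3,7-dimethyldeca-2,6,9-trien-4-yl]oxy}dimethylsilane
Product: 12 (2E,4S,6Z)-4-[(tert-butyldimethylsilyl)oxy]-3,7-dimethyldeca-2,6,9-trienal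
Conditions: PPTS (cat.), THF/H2O (4:1), rt
Reagents that add atoms: water, O
Why: Acid-catalysed acetal hydrolysis: the allylic dimethyl acetal ionises through a conjugated oxocarbenium ion far faster than the secondary silyl ether is cleaved, which should unveil the (E)-enal without moving either alkene.

Step 7
Reactants: 12 (2E,4S,6Z)-4-[(tert-butyldimethylsilyl)oxy]-3,7-dimethyldeca-2,6,9-trienal; 13 3-methylbuta-1,2-diene
Product: 16 (4R,5E,7S,9Z)-7-[(tert-butyldimethylsilyl)oxy]-3,3,6,10-tetramethyltrideca-1,5,9,12-tetraen-4-ol, via prenyl(diisopinocampheyl)borane 14 (not isolated), via diisopinocampheylborinate ester 15 (not isolated)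
Conditions: (−)-Ipc2BH [diisopinocampheylborane from (+)-α-pinene], 13 (slight excess), THF, −25 °C; then 12, Et2O, −78 °C; then NaOH, H2O2, 0 °C to rt
Reagents that add atoms: none
Why: Reagent-controlled allylboration (reverse prenylation): the prenylborane formed by hydroboration of the allene adds 1,2 to the enal through a chair six-membered transition state with its γ-carbon, creating the C1–C11 bond, the quaternary carbon and the vinyl group at once, and the isopinocampheyl groups derived from (+)-α-pinene should direct attack on the Si face of the aldehyde, which is 1R because C11 outranks C2.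

Step 8
Reactants: 17 4-hydroxy-3-methoxybenzoic acid (vanillic acid)
Product: 19 4-[(tert-butyldimethylsilyl)oxy]-3-methoxybenzoic acid, via bis-silylated vanillic acid 18 (not isolated)
Conditions: TBSCl (2.5 equiv), imidazole, DMF, rt; then AcOH/THF/H2O, rt
Reagents that add atoms: tert-butyldimethylsilyl chloride, CC(C)(C)[Si](C)(C)Cl
Why: Silylation followed by selective solvolysis of the labile silyl ester should leave the aryl silyl ether, giving an acid whose phenol protection is removed together with the C4 silyl ether in the last step.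

Step 9
Reactants: 16 (4R,5E,7S,9Z)-7-[(tert-butyldimethylsilyl)oxy]-3,3,6,10-tetramethyltrideca-1,5,9,12-tetraen-4-ol; 19 4-[(tert-butyldimethylsilyl)oxy]-3-methoxybenzoic acid
Product: 21 (4R,5E,7S,9Z)-7-[(tert-butyldimethylsilyl)oxy]-3,3,6,10-tetramethyltrideca-1,5,9,12-tetraen-4-yl 4-[(tert-butyldimethylsilyl)oxy]-3-methoxybenzoate, via mixed anhydride 20 (not isolated)
Conditions: 19, 2,4,6-trichlorobenzoyl chloride, Et3N, toluene, rt; then 16, DMAP, toluene, 60 °C
Reagents that add atoms: none
Why: Yamaguchi esterification: DMAP attacks the mixed anhydride at the less hindered vanilloyl carbonyl and the resulting acylpyridinium acylates the hindered neopentylic allylic alcohol at oxygen, so C1 keeps its configuration.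

Step 10
Reactants: 21 (4R,5E,7S,9Z)-7-[(tert-butyldimethylsilyl)oxy]-3,3,6,10-tetramethyltrideca-1,5,9,12-tetraen-4-yl 4-[(tert-butyldimethylsilyl)oxy]-3-methoxybenzoate
Product: 22 (1R,2E,4S,6Z,9E)-4-[(tert-butyldimethylsilyl)oxy]-3,7,11,11-tetramethylcycloundeca-2,6,9-trien-1-yl 4-[(tert-butyldimethylsilyl)oxy]-3-methoxybenzoate
Conditions: second-generation Grubbs catalyst (H2IMes)(PCy3)Cl2Ru=CHPh (10 mol %), 1,4-benzoquinone (20 mol %), toluene (0.5 mM, slow addition of 21), 80 °C, argon sparge
Reagents that add atoms: none
Why: The ruthenium alkylidene loads on the unhindered allyl terminus (C9), the new carbene adds to the C10 vinyl group through a ruthenacyclobutane ([2+2]/retro-[2+2]) and ethene is lost, which the argon sparge makes irreversible. The closest known reaction type is ring-closing metathesis to eleven-membered humulane carbocycles that already hold two trisubstituted ring alkenes. The single ring closed is the eleven-membered carbocycle, formed end-to-end from the two terminal alkene carbons; no smaller ring can compete, because metathesis of either terminal alkene with its nearest trisubstituted alkene would give a cyclopropene or cyclobutene. No stereocentre is created: C1 (R) and C4 (S) are carried through, and the C9=C10 geometry is erased in step 11. The step needs chemoselectivity for the two monosubstituted alkenes over C2=C3 and C6=C7 and cyclisation over oligomerisation; the trisubstituted alkenes are flanked by oxygenated or branched carbons and should stay inert, while high dilution, the gem-dimethyl group at C11 and the two rigid alkenes (one E, one Z) pre-fold the chain. Both oxygens are capped, so no ruthenium hydride can isomerise an allylic alcohol, and benzoquinone suppresses migration of the skipped C6=C7/C9 diene.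

Step 11
Reactants: 22 (1R,2E,4S,6Z,9E)-4-[(tert-butyldimethylsilyl)oxy]-3,7,11,11-tetramethylcycloundeca-2,6,9-trien-1-yl 4-[(tert-butyldimethylsilyl)oxy]-3-methoxybenzoate
Product: 23 (1R,2E,4S,6Z)-4-[(tert-butyldimethylsilyl)oxy]-3,7,11,11-tetramethylcycloundeca-2,6-dien-1-yl 4-[(tert-butyldimethylsilyl)oxy]-3-methoxybenzoate
Conditions: 2-nitrobenzenesulfonohydrazide (excess, in portions), Et3N, CH2Cl2, rt
Reagents that add atoms: none
Why: Diimide reduction: concerted syn transfer of two hydrogens from diazene, generated in the flask from the sulfonylhydrazide, is fastest for the least substituted alkene, so the disubstituted C9=C10 bond should be saturated while the two trisubstituted alkenes, the allylic ester (no hydrogenolysis) and the silyl ethers remain.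

Step 12
Reactants: 23 (1R,2E,4S,6Z)-4-[(tert-butyldimethylsilyl)oxy]-3,7,11,11-tetramethylcycloundeca-2,6-dien-1-yl 4-[(tert-butyldimethylsilyl)oxy]-3-methoxybenzoate
Product: 24 (1R,2E,4S,6Z)-4-hydroxy-3,7,11,11-tetramethylcycloundeca-2,6-dien-1-yl 4-hydroxy-3-methoxybenzoate (target)
Conditions: TBAF, AcOH, THF, 0 °C to rt
Reagents that add atoms: none
Why: Fluoride-mediated desilylation cleaves the aryl and the secondary allylic silyl ethers in one operation, the acetic acid buffer keeping the hindered vanillate ester and both ring alkenes untouched.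

Compound list
1 | 2,2-dimethoxyacetaldehyde | COC(OC)C=O | starting material
2 | 2-(triphenyl-λ5-phosphanylidene)propanal | CC(C=O)=P(c1ccccc1)(c1ccccc1)c1ccccc1 | starting material
3 | (2E)-4,4-dimethoxy-2-methylbut-2-enal | COC(OC)/C=C(\C)C=O | intermediate
4 | allenylboronic acid pinacol ester (4,4,5,5-tetramethyl-2-(propa-1,2-dien-1-yl)-1,3,2-dioxaborolane) | C=C=CB1OC(C)(C)C(C)(C)O1 | starting material
5 | pinacol borate ester of 6 (O–B(pin) at C4) | COC(OC)/C=C(\C)[C@@H](OB1OC(C)(C)C(C)(C)O1)CC#C | intermediate
6 | (4S,5E)-7,7-dimethoxy-5-methylhept-5-en-1-yn-4-ol | COC(OC)/C=C(\C)[C@@H](O)CC#C | intermediate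
7 | 3-bromoprop-1-ene (allyl bromide) | C=CCBr | starting material
8 | (2E,4S)-1,1-dimethoxy-3-methyldeca-2,9-dien-6-yn-4-ol | COC(OC)/C=C(\C)[C@@H](O)CC#CCC=C | intermediate
9 | bromomagnesium alkoxide of the C6-bromomagnesio alkene (syn adduct of Me–MgBr across the alkyne of 8) | COC(OC)/C=C(\C)[C@@H](O[Mg]Br)C/C([Mg]Br)=C(/C)CC=C | intermediate
10 | (2E,4S,6Z)-1,1-dimethoxy-3,7-dimethyldeca-2,6,9-trien-4-ol | COC(OC)/C=C(\C)[C@@H](O)C/C=C(/C)CC=C | intermediate
11 | tert-butyl{[(2E,4S,6Z)-1,1-dimethoxy-3,7-dimethyldeca-2,6,9-trien-4-yl]oxy}dimethylsilane | COC(OC)/C=C(\C)[C@@H](O[Si](C)(C)C(C)(C)C)C/C=C(/C)CC=C | intermediate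
12 | (2E,4S,6Z)-4-[(tert-butyldimethylsilyl)oxy]-3,7-dimethyldeca-2,6,9-trienal | O=C/C=C(\C)[C@@H](O[Si](C)(C)C(C)(C)C)C/C=C(/C)CC=C | intermediate
13 | 3-methylbuta-1,2-diene | CC(C)=C=C | starting material
14 | (3-methylbut-2-en-1-yl)diisopinocampheylborane, Ipc groups from (+)-α-pinene | CC(C)=CCB([C@@H]1C[C@@H]2C[C@H]([C@H]1C)C2(C)C)[C@@H]1C[C@@H]2C[C@H]([C@H]1C)C2(C)C | intermediate
15 | diisopinocampheylborinate ester of 16 (O–B(Ipc)2 at C4 of the chain) | C=CC(C)(C)[C@H](OB([C@@H]1C[C@@H]2C[C@H]([C@H]1C)C2(C)C)[C@@H]1C[C@@H]2C[C@H]([C@H]1C)C2(C)C)/C=C(\C)[C@@H](O[Si](C)(C)C(C)(C)C)C/C=C(/C)CC=C | intermediate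
16 | (4R,5E,7S,9Z)-7-[(tert-butyldimethylsilyl)oxy]-3,3,6,10-tetramethyltrideca-1,5,9,12-tetraen-4-ol | C=CC(C)(C)[C@H](O)/C=C(\C)[C@@H](O[Si](C)(C)C(C)(C)C)C/C=C(/C)CC=C | intermediate
17 | 4-hydroxy-3-methoxybenzoic acid (vanillic acid) | COc1cc(C(=O)O)ccc1O | starting material
18 | tert-butyldimethylsilyl 4-[(tert-butyldimethylsilyl)oxy]-3-methoxybenzoate | COc1cc(C(=O)O[Si](C)(C)C(C)(C)C)ccc1O[Si](C)(C)C(C)(C)C | intermediate
19 | 4-[(tert-butyldimethylsilyl)oxy]-3-methoxybenzoic acid | COc1cc(C(=O)O)ccc1O[Si](C)(C)C(C)(C)C | intermediate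
20 | 4-[(tert-butyldimethylsilyl)oxy]-3-methoxybenzoic 2,4,6-trichlorobenzoic anhydride | COc1cc(C(=O)OC(=O)c2c(Cl)cc(Cl)cc2Cl)ccc1O[Si](C)(C)C(C)(C)C | intermediate
21 | (4R,5E,7S,9Z)-7-[(tert-butyldimethylsilyl)oxy]-3,3,6,10-tetramethyltrideca-1,5,9,12-tetraen-4-yl 4-[(tert-butyldimethylsilyl)oxy]-3-methoxybenzoate | C=CC(C)(C)[C@H](OC(=O)c1ccc(O[Si](C)(C)C(C)(C)C)c(OC)c1)/C=C(\C)[C@@H](O[Si](C)(C)C(C)(C)C)C/C=C(/C)CC=C | intermediate
22 | (1R,2E,4S,6Z,9E)-4-[(tert-butyldimethylsilyl)oxy]-3,7,11,11-tetramethylcycloundeca-2,6,9-trien-1-yl 4-[(tert-butyldimethylsilyl)oxy]-3-methoxybenzoate | COc1cc(C(=O)O[C@@H]2/C=C(\C)[C@@H](O[Si](C)(C)C(C)(C)C)C/C=C(/C)C/C=C/C2(C)C)ccc1O[Si](C)(C)C(C)(C)C | intermediate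
23 | (1R,2E,4S,6Z)-4-[(tert-butyldimethylsilyl)oxy]-3,7,11,11-tetramethylcycloundeca-2,6-dien-1-yl 4-[(tert-butyldimethylsilyl)oxy]-3-methoxybenzoate | COc1cc(C(=O)O[C@@H]2/C=C(\C)[C@@H](O[Si](C)(C)C(C)(C)C)C/C=C(/C)CCCC2(C)C)ccc1O[Si](C)(C)C(C)(C)C | intermediate
24 | (1R,2E,4S,6Z)-4-hydroxy-3,7,11,11-tetramethylcycloundeca-2,6-dien-1-yl 4-hydroxy-3-methoxybenzoate | COc1cc(C(=O)O[C@@H]2/C=C(\C)[C@@H](O)C/C=C(/C)CCCC2(C)C)ccc1O | target

Total step count: 12. Longest linear sequence: 11 steps (steps 1–7 and 9–12); step 8 prepares the acid partner.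

Steps most likely to fail

1. Step 10 (ring-closing metathesis). What may go wrong: intermolecular metathesis through the allyl terminus (dimers, oligomers) outruns the strained eleven-membered closure at the neopentyl vinyl group, which is further shielded by the neighbouring aroyloxy group; the skipped diene may also migrate into conjugation before closure. Fallback, changing the oxidation level at C1 and the order of events: it sets out from alcohol 16. Dess–Martin oxidation should give the enone (5E,7S,9Z)-7-[(tert-butyldimethylsilyl)oxy]-3,3,6,10-tetramethyltrideca-1,5,9,12-tetraen-4-one F1, in which C1 is planar and carries no bulky substituent beside the vinyl group. Ring-closing metathesis of this humulenone-type substrate under the conditions of step 10 should give the macrocyclic trienone (2E,4S,6Z,9E)-4-[(tert-butyldimethylsilyl)oxy]-3,7,11,11-tetramethylcycloundeca-2,6,9-trien-1-one F2. Corey–Bakshi–Shibata reduction with (S)-2-methyl-CBS-oxazaborolidine and catecholborane, with quaternary C11 acting as the large group, should restore the 1R carbinol as (1R,2E,4S,6Z,9E)-4-[(tert-butyldimethylsilyl)oxy]-3,7,11,11-tetramethylcycloundeca-2,6,9-trien-1-ol F3. Yamaguchi esterification of this alcohol with 19 (through 20, as in step 9) comes back to the route at 22.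

2. Step 11 (diimide reduction). What may go wrong: loss of chemoselectivity, either because the strained (E)-C2=C3 ring alkene competes for diimide (over-reduction) or because the C9=C10 alkene, shielded by the gem-dimethyl group, reacts too slowly (incomplete reduction). Fallback, changing the reduction manifold from strain-sensitive group transfer to coordination-controlled catalysis: it sets out from 22 and returns at 23 by homogeneous hydrogenation with RhCl(PPh3)3 under H2 (1 atm, benzene/EtOH, rt), which binds and reduces disubstituted alkenes but not trisubstituted ones and does not cleave allylic esters; it makes no new compound (F0).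

3. Step 4 (iron-catalysed carbomagnesiation). What may go wrong: erosion of regio- or stereocontrol in the carbometallation (methyl delivered to the proximal carbon, or loss of syn addition), or isomerisation of the skipped enyne to an allene or conjugated enyne under the basic, iron-containing conditions. Fallback, making the (Z)-alkene separately by a stereospecific trans-hydroalumination and joining it through the C4–C5 bond: it sets out from enal 3 and returns at 10. But-2-yn-1-ol is reduced with NaAlH2(OCH2CH2OCH3)2 and the alkenylalane is quenched with iodine to give (2Z)-3-iodobut-2-en-1-ol F4. Stille coupling with allyltributylstannane (Pd(PPh3)4, DMF) should give (2Z)-3-methylhexa-2,5-dien-1-ol F5, and MsCl, LiCl and collidine convert it into (2Z)-1-chloro-3-methylhexa-2,5-diene F6. The allylic barium reagent made from this chloride with activated barium (from BaI2 and lithium biphenylide, THF, −78 °C) adds to 3 at its α-carbon with retention of the Z geometry. This gives the racemic carbinol, that is 10 together with its enantiomer (2E,4R,6Z)-1,1-dimethoxy-3,7-dimethyldeca-2,6,9-trien-4-ol F7. Dess–Martin oxidation of the racemate gives (2E,6Z)-1,1-dimethoxy-3,7-dimethyldeca-2,6,9-trien-4-one F8, and Corey–Bakshi–Shibata reduction with (R)-2-methyl-CBS-oxazaborolidine and catecholborane (alkenyl as the large group) should give 10.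

Further compounds
F1 | step 10 | (5E,7S,9Z)-7-[(tert-butyldimethylsilyl)oxy]-3,3,6,10-tetramethyltrideca-1,5,9,12-tetraen-4-one | C=CC(C)(C)C(=O)/C=C(\C)[C@@H](O[Si](C)(C)C(C)(C)C)C/C=C(/C)CC=C
F2 | step 10 | (2E,4S,6Z,9E)-4-[(tert-butyldimethylsilyl)oxy]-3,7,11,11-tetramethylcycloundeca-2,6,9-trien-1-one | O=C1/C=C(\C)[C@@H](O[Si](C)(C)C(C)(C)C)C/C=C(/C)C/C=C/C1(C)C
F3 | step 10 | (1R,2E,4S,6Z,9E)-4-[(tert-butyldimethylsilyl)oxy]-3,7,11,11-tetramethylcycloundeca-2,6,9-trien-1-ol | O[C@@H]1/C=C(\C)[C@@H](O[Si](C)(C)C(C)(C)C)C/C=C(/C)C/C=C/C1(C)C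
F0 | step 11 | none | none
F4 | step 4 | (2Z)-3-iodobut-2-en-1-ol | C/C(I)=C/CO
F5 | step 4 | (2Z)-3-methylhexa-2,5-dien-1-ol | C=CC/C(C)=C\CO
F6 | step 4 | (2Z)-1-chloro-3-methylhexa-2,5-diene | C=CC/C(C)=C\CCl
F7 | step 4 | (2E,4R,6Z)-1,1-dimethoxy-3,7-dimethyldeca-2,6,9-trien-4-ol | COC(OC)/C=C(\C)[C@H](O)C/C=C(/C)CC=C
F8 | step 4 | (2E,6Z)-1,1-dimethoxy-3,7-dimethyldeca-2,6,9-trien-4-one | COC(OC)/C=C(\C)C(=O)C/C=C(/C)CC=C
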